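**Strategy.** Everything rests on cutting the N1–C3' bond between ring A (the 2,3,5-tribromoindole) and ring B (the 2',4',5'-tribromoindole). In ring B this bond lies next to the C2'–Br carbon, so ring B is carried as a 3-bromooxindole: its C3 is electrophilic (polarity-reversed) and its lactam carbonyl is a masked C2'–Br. Ring A is carried as 5-bromoindoline, whose nitrogen is the only nucleophilic site. The key step joins racemic 3,4,5-tribromooxindole and 5-bromoindoline in one operation through the transient indol-2-one, giving a 3-(indolin-1-yl)oxindole that already holds three of the six bromines. Dehydrogenation, lactam deoxybromination and two NBS brominations then finish both pyrrole rings.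

Key step: step 4

Remark: the target SMILES defines neither a stereocenter nor an axis, so the hindered N1–C3' axis is accepted as the racemate; primed locants refer to ring B, unprimed ones to ring A.

Step 1
Reactants: 1 4-bromoisatin (4-bromoindoline-2,3-dione)
Product: 2 4,5-dibromoisatin (4,5-dibromoindoline-2,3-dione)
Conditions: NBS (1.05 equiv), conc. H2SO4, 0 °C to rt; ice quench; recrystallisation from AcOH
Reagents that add atoms: N-bromosuccinimide, O=C1CCC(=O)N1Br
Why: Electrophilic aromatic bromination (SEAr) should go to C5, which is para to the lactam nitrogen and ortho to the C4 bromine and is the site where isatins brominate first, with any 7-bromo isomer removed by crystallisation.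

Step 2
Reactants: 2 4,5-dibromoisatin
Product: 4 4,5-dibromo-3-diazoindolin-2-one, via tosylhydrazone 3 (not isolated)
Conditions: TsNHNH2 (1.05 equiv), MeOH, 65 °C; then aq NaOH (0.2 M), rt to 50 °C; neutralisation with CO2
Reagents that add atoms: p-toluenesulfonyl hydrazide, Cc1ccc(cc1)S(=O)(=O)NN
Why: Condensation of the reactive C3 ketone with tosylhydrazide gives hydrazone 3, whose anion expels p-toluenesulfinate in aqueous base (Bamford–Stevens-type fragmentation of a tosylhydrazone, the classical entry to 3-diazooxindoles), the diazo group being stabilised by the lactam carbonyl.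

Step 3
Reactants: 4 4,5-dibromo-3-diazoindolin-2-one
Product: 5 3,4,5-tribromoindolin-2-one (racemic)
Conditions: HBr (33% in AcOH, 1.2 equiv), CH2Cl2, 0 °C; concentrated and used at once
Reagents that add atoms: hydrogen bromide, Br
Why: Hydrohalogenation of an α-diazo lactam: HBr protonates the diazo carbon, N2 leaves and bromide is captured at C3', which should give the benzylic bromide as a racemate (no control is needed, since the centre is erased in step 6) and leave the aryl bromides untouched.

Step 4
Reactants: 5 3,4,5-tribromoindolin-2-one (racemic); 6 5-bromoindoline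
Product: 8 4,5-dibromo-3-(5-bromoindolin-1-yl)indolin-2-one (racemic), via indol-2-one 7 (not isolated)
Conditions: 5 added dropwise to 6 (2 equiv) and iPr2NEt (1.5 equiv), MeCN, −20 °C to rt, argon
Reagents that add atoms: none
Why: iPr2NEt removes HBr from 5 across N1'–H and C3'–Br to give the transient aza-ortho-xylylene 7, whose strongly electrophilic C3' takes up the indoline nitrogen in a conjugate addition that restores the benzene ring, and direct SN2 displacement of the benzylic α-bromo lactam converges on the same product. The closest known reaction type is the amination of 3-halooxindoles by amines through base-generated indol-2-ones. No ring is closed: the step only joins the two intact bicycles through the N1–C3' bond. The new C3' stereocenter forms without control as a racemate and is erased when ring B is aromatised in step 6. The step needs N- over C-attack and cross-coupling over self-condensation of 7 with the enolate of 5 (isoindigo-type dimers); the saturated C2–C3 and the C5 bromine leave nitrogen as the only nucleophilic site of 6, and slow addition of 5 to excess 6 under a weak amine base keeps both 7 and the enolate at low concentration. The small, reactive electrophile should tolerate the peri C4' bromine that would hamper a metal-catalysed N-arylation.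

Step 5
Reactants: 8 4,5-dibromo-3-(5-bromoindolin-1-yl)indolin-2-one (racemic)
Product: 9 4,5-dibromo-3-(5-bromo-1H-indol-1-yl)indolin-2-one (racemic)
Conditions: DDQ (1.05 equiv), 1,4-dioxane, 0 °C to rt, argon
Reagents that add atoms: none
Why: DDQ dehydrogenation of an N-substituted indoline to the indole (hydride abstraction at C2 next to nitrogen, then loss of the C3 proton) is driven by aromatisation and should outpace attack at the hindered, carbonyl-deactivated C3'–H, so the racemic C3' centre is carried through unchanged.

Step 6
Reactants: 9 4,5-dibromo-3-(5-bromo-1H-indol-1-yl)indolin-2-one (racemic)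
Product: 10 2,4,5-tribromo-3-(5-bromo-1H-indol-1-yl)-1H-indole
Conditions: POBr3 (2.5 equiv), imidazole (1.2 equiv), ClCH2CH2Cl (dilute), 80 °C; aq NaHCO3 work-up
Reagents that add atoms: phosphorus oxybromide, O=P(Br)(Br)Br
Why: Deoxybromination of the lactam by POBr3 (Vilsmeier-type O-activation, bromide addition–elimination at C2' and loss of the C3' proton), the known conversion of oxindoles into 2-bromoindoles, aromatises ring B, installs C2'–Br and erases the C3' stereocenter, while imidazole buffers HBr and dilution disfavours attack of the free C3 of ring A on the activated lactam.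

Step 7
Reactants: 10 2,4,5-tribromo-3-(5-bromo-1H-indol-1-yl)-1H-indole
Product: 12 Rivularin A (2,3,5,2',4',5'-hexabromo-1'H-1,3'-biindole), via pentabromide 11 (not isolated)
Conditions: NBS (1.0 equiv), dry DMF, −20 to 0 °C; then NBS (1.1 equiv), 0 °C to rt, dark; aq Na2S2O3 work-up
Reagents that add atoms: N-bromosuccinimide, O=C1CCC(=O)N1Br
Why: Electrophilic bromination by NBS should occur first at C3 of ring A, the only free indole β-position, and the second equivalent then brominates C2 of the resulting N-substituted 3-bromoindole (the known stepwise 2,3-dibromination of N-substituted indoles), ring B being deactivated by three bromines and having no free pyrrole carbon.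

**Compound list**

1 | 4-bromoisatin (4-bromoindoline-2,3-dione) | O=C1Nc2cccc(Br)c2C1=O | starting material
2 | 4,5-dibromoisatin (4,5-dibromoindoline-2,3-dione) | O=C1Nc2ccc(Br)c(Br)c2C1=O | intermediate
3 | (Z)-4,5-dibromoisatin 3-(p-toluenesulfonyl)hydrazone (not isolated; geometry of no consequence) | O=C1Nc2ccc(Br)c(Br)c2/C1=N/NS(=O)(=O)c1ccc(C)cc1 | intermediate
4 | 4,5-dibromo-3-diazoindolin-2-one | O=C1Nc2ccc(Br)c(Br)c2C1=[N+]=[N-] | intermediate
5 | 3,4,5-tribromoindolin-2-one (racemic, used fresh) | O=C1Nc2ccc(Br)c(Br)c2C1Br | intermediate
6 | 5-bromoindoline | Brc1ccc2c(c1)CCN2 | starting material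
7 | 4,5-dibromo-2H-indol-2-one (aza-ortho-xylylene, not isolated) | O=C1N=C2C=CC(Br)=C(Br)C2=C1 | intermediate
8 | 4,5-dibromo-3-(5-bromoindolin-1-yl)indolin-2-one (racemic) | O=C1Nc2ccc(Br)c(Br)c2C1N1CCc2cc(Br)ccc21 | intermediate
9 | 4,5-dibromo-3-(5-bromo-1H-indol-1-yl)indolin-2-one (racemic) | O=C1Nc2ccc(Br)c(Br)c2C1n1ccc2cc(Br)ccc21 | intermediate
10 | 2,4,5-tribromo-3-(5-bromo-1H-indol-1-yl)-1H-indole | Brc1ccc2c(c1)ccn2-c1c(Br)[nH]c2ccc(Br)c(Br)c12 | intermediate
11 | 3,5,2',4',5'-pentabromo-1'H-1,3'-biindole (not isolated) | Brc1ccc2c(c1)c(Br)cn2-c1c(Br)[nH]c2ccc(Br)c(Br)c12 | intermediate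
12 | Rivularin A (2,3,5,2',4',5'-hexabromo-1'H-1,3'-biindole) | Brc1ccc2c(c1)c(Br)c(Br)n2-c1c(Br)[nH]c2ccc(Br)c(Br)c12 | target

**Total step count:** 7 steps.
**Longest linear sequence:** 7 steps (1 to 12); 6 is bought and enters at step 4.

**Steps most likely to fail**

1. Step 4. C3'-deprotonation of 5 may compete, so that its enolate adds to 7 and self-condensation outruns amination. The peri C4' bromine may also slow attack of the weakly basic arylamine. The fallback sets out from diazo compound 4 and amine 6 and forms the same N1–C3' bond by carbenoid N–H insertion. With Rh2(OAc)4 (1 mol %) in ClCH2CH2Cl at 40–60 °C and slow addition of 4, the dirhodium carbenoid at C3' should be intercepted by the indoline nitrogen (ammonium ylide, then 1,2-proton shift). It returns to the route at 8, bypasses step 3 and makes no new compound (F0).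

2. Step 6. Activation of the hindered lactam may be incomplete, or the free C3 of ring A of a second molecule may attack the activated lactam (Vilsmeier-type oligomerisation). The fallback sets out from 9 and avoids an electrophilic lactam altogether. BH3·THF (THF, 0 °C to reflux, acidic work-up) should reduce the 3-monosubstituted oxindole to the indole, giving 4,5-dibromo-3-(5-bromo-1H-indol-1-yl)-1H-indole F1. NBS (3.1 equiv, DMF, 0 °C to rt) should then brominate C3 of ring A, the now free C2' of ring B and C2 of ring A. The fallback returns to the route at 12.

3. Step 7. The second equivalent of electrophilic bromine may be diverted to ring B (N-bromination, ipso attack at C3') or to a benzo position before the hindered, deactivated C2 of ring A reacts. The fallback sets out from 10 and enforces site selectivity with a removable acyl group on ring B.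
   - Boc2O and catalytic DMAP in MeCN should give tert-butyl 2,4,5-tribromo-3-(5-bromo-1H-indol-1-yl)-1H-indole-1-carboxylate F2, in which ring B has no N–H and is further deactivated.
   - NBS (2.2 equiv, DMF, 0 °C to rt) should then pass through tert-butyl 2,4,5-tribromo-3-(3,5-dibromo-1H-indol-1-yl)-1H-indole-1-carboxylate F3 (not isolated) to tert-butyl 2,4,5-tribromo-3-(2,3,5-tribromo-1H-indol-1-yl)-1H-indole-1-carboxylate F4.
   - TFA in CH2Cl2 at rt removes the carbamate and returns to the route at 12.

**Further compounds**

F0 | step 4 | none | none
F1 | step 6 | 4,5-dibromo-3-(5-bromo-1H-indol-1-yl)-1H-indole | Brc1ccc2c(c1)ccn2-c1c[nH]c2ccc(Br)c(Br)c12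
F2 | step 7 | tert-butyl 2,4,5-tribromo-3-(5-bromo-1H-indol-1-yl)-1H-indole-1-carboxylate | CC(C)(C)OC(=O)n1c(Br)c(-n2ccc3cc(Br)ccc32)c2c(Br)c(Br)ccc21
F3 | step 7 | tert-butyl 2,4,5-tribromo-3-(3,5-dibromo-1H-indol-1-yl)-1H-indole-1-carboxylate | CC(C)(C)OC(=O)n1c(Br)c(-n2cc(Br)c3cc(Br)ccc32)c2c(Br)c(Br)ccc21
F4 | step 7 | tert-butyl 2,4,5-tribromo-3-(2,3,5-tribromo-1H-indol-1-yl)-1H-indole-1-carboxylate | CC(C)(C)OC(=O)n1c(Br)c(-n2c(Br)c(Br)c3cc(Br)ccc32)c2c(Br)c(Br)ccc21
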